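Read in percent of the starting material charged, the earlier runs tempt one to cut that charge, with 100.4% at the last reading in south-west against 61.1% in north, but that percentage carries the charge in its denominator.

| flask | starting material | partner | free catalyst | impurity | remark | time |
|---|---|---|---|---|---|---|
| north | 0.19 M | 0.114 M | 0.21 mM | 47 µM | run made earlier |  |
| south-west | 0.095 M | 0.114 M | 0.21 mM | 47 µM | run made earlier |  |
| west | 0.14 M | 0.114 M | 0.21 mM | 47 µM | run made earlier |  |
| epsilon | 0.19 M | 0.114 M (fed, over 12.0 min) | 0.21 mM | 47 µM | all but partner at the start; partner goes in evenly over 12.0 min, the run ends at 15 min | 15 min |
| theta | 0.19 M | 0.114 M | 0.21 mM | 47 µM | a closed flask charged with all of it at once and left for 15 min | 15 min |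
| gamma | 0.19 M (fed, over 12.0 min) | 0.114 M | 0.21 mM | 47 µM | all but starting material at the start; starting material goes in evenly over 12.0 min, the run ends at 15 min | 15 min |
| delta | 0.19 M | 0.114 M | 0.21 mM | 47 µM | a single well-mixed tank run continuously and read at steady state, 15 min in it on average |  |

- north (time / min: target / %): 1.33: 60.8; 2.00: 60.6; 3.00: 60.4; 4.00: 59.5; 6.00: 59.5; 10.0: 60.3; 15.0: 61.1
- south-west (time / min: target / %): 0.833: 90.7; 2.50: 100.7; 4.00: 100.8; 6.00: 99.5; 10.0: 100.8; 12.0: 99.8; 15.0: 100.4
- west (time / min: target / %): 0.833: 69.7; 2.50: 82.6; 4.00: 80.4; 6.00: 82.2; 10.0: 80.9; 12.0: 82.3; 15.0: 80.9

(readings scatter by 0.5 percentage points)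

- the stated concentrations are those of everything mixed, before any reaction; amounts are the same in each set-up
- steps under discussion: partner + free catalyst -> catalyst intermediate A; starting material + catalyst intermediate A -> catalyst intermediate B; catalyst intermediate B -> catalyst intermediate C; catalyst intermediate C -> free catalyst + target; free catalyst + impurity -> spent catalyst
- the feed brings no volume worth counting
- the earlier runs were made in a closed, stirred flask

- the set-up with the highest amount of target at the outlet or at the end, in percent of the starting material put in ("none" if the first two lie within 2 percentage points) (epsilon / theta / gamma / delta / none)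
- amount of target at the outlet or at the end, in percent of the starting material put in, epsilon
- amount of target at the outlet or at the end, in percent of the starting material put in, theta
- amount of target at the outlet or at the end, in percent of the starting material put in, gamma
- amount of target at the outlet or at the end, in percent of the starting material put in, delta

1. Main reaction. Multiplied back by the charges, the last readings give 0.116 M of target in north and 0.113 M in west, both near the partner charge of 0.114 M. South-west gives 0.0954 M, near its starting material charge of 0.095 M. So the readings fit one target from one partner and one starting material, and the lesser charge is the limiting reagent.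

2. The carried quantity. The yield ceiling, the smaller of one and the partner charge over the starting material charge, is 60.0% for this recipe. Control changes hands at equal charges: south-west has 1.20 equivalents of partner, west 0.814.

3. Impurity. Its charge is 22.4% of the catalyst charge, so at one to one it can hold that share of the catalyst. The earlier runs carried the same two charges and still reached their plateaus.

4. Feeds. The first south-west reading gives a mean pace of target of 0.103 M min⁻¹ up to 0.833 min, about ten times the partner feed of 0.009500 M min⁻¹. It also exceeds the starting material feed of 0.0158 M min⁻¹. So this reckoning puts epsilon, theta and gamma at the ceiling.

5. Tank. Partner passes through at 0.007600 M min⁻¹, also below that pace, so delta should stand slightly under the ceiling, and the best is none.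

The forecast gives 59.9% for epsilon, 60% for theta, 59.9% for gamma and 58.3% for delta, with best none, on the ground that “the lesser reagent caps the yield”.

The flasks give 60.0% for epsilon, 60.0% for theta, 60.0% for gamma and 59.9% for delta, so the best is none.

partner + free catalyst → catalyst intermediate A (k = 4100 M⁻¹ s⁻¹); starting material + catalyst intermediate A → catalyst intermediate B (k = 1000 M⁻¹ s⁻¹); catalyst intermediate B → catalyst intermediate C (k = 25.0 s⁻¹); catalyst intermediate C → free catalyst + target (k = 28.0 s⁻¹); free catalyst + impurity → spent catalyst (k = 5300 M⁻¹ s⁻¹) In theta, half the turnover of starting material with catalyst intermediate A is done by 0.413 min, far earlier than the reading at 15 min, and 100% of it by 3.00 min. At the end, theta holds 0% of its partner and 40% of its starting material, with target at the ceiling of 60.0%. A neighbour of theta with 0.76 M of starting material has a ceiling of 15.0% and gives 15.0%. Another neighbour of theta, with 0.076 M of starting material, has a ceiling of 100% and gives 100%, with 33% of its partner left.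

The readings were generated by integration for an exercise, noise included.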